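## Analysis of the target

The target is an isoflavan. Ring A (C4a to C8a, OMe at C5, OH at C7) is fused to a dihydropyran ring (O1, C2, C3, C4), and C3 carries ring B, a phenyl ring with OH at C2', a prenyl group at C3' and OMe at C4'. C3 is the only stereocentre and reads as (R) from the SMILES (C2 > C1' > C4 > H). It lies between two methylene groups, so no neighbouring function can relay stereochemistry to it, and it cannot epimerise once the ring is closed. The sensitive parts are the prenyl olefin next to a free phenol (acid closes it to a 2,2-dimethylchroman, and hydrogenation or hydrogenolysis reduces it) and the very electron-rich ring A. The difficulties are making a lone benzylic stereocentre catalytically, placing the prenyl group between two oxygens on ring B, differentiating the three oxygens of ring A, and removing protecting groups without acid or hydrogen. The plan rests on one feature: C4 is a benzylic CH2 ortho to the phenolic O1 of ring A, which is a masked o-quinone methide with electrophilic C4 and nucleophilic O1. C3 and C2 are then the α-carbon and the carbonyl carbon of a ring B arylacetaldehyde, so one amine-catalysed annulation can form C3–C4 and O1–C2, close the pyran ring and set C3.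

## Retrosynthetic reasoning

The last operation frees the two phenols of 18 from the bis-allyl ether 17. Allyl ethers are chosen because zerovalent palladium removes them under neutral conditions, so the prenyl olefin beside the new 2'-OH is never exposed to acid. Acetal-type protecting groups were rejected for two reasons. Their removal needs acid next to the prenyl group. Worse, an acetal ortho to the side chain would be lost during the acidic enol ether hydrolysis that makes aldehyde 13, and the freed phenol would cyclise to a benzofuran.

Chroman 17 is opened at O1–C2 to give diol 16. This bond is cut because the annulation delivers C2 at the aldehyde level, as a lactol. Direct ionic deoxygenation of the lactol would pass through an oxocarbenium ion at C2, which can lose the C3 proton and scramble the stereocentre. Reduction to the primary alcohol under basic conditions, followed by a neutral Mitsunobu closure, never involves C3.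

Diol 16 comes from lactol 15, which is cut at C3–C4 and O1–C2. This gives o-quinone methide 14, released from sulfone 5, and arylacetaldehyde 13, activated as its enamine by a chiral secondary amine. These two bonds are chosen because they split the molecule into its ring A and ring B halves at the only stereocentre. The forward reaction must add the enamine carbon to the exocyclic CH2 of 14 on one face and then trap the aldehyde with the ring A phenol. The α-aryl centre is labile while it is an aldehyde, so reduction to 16 follows in the same flask.

Sulfone 5 is traced to salicylaldehyde 3 by a sulfinate displacement on benzylic alcohol 4. The formyl carbon of 3 is the future C4, so the position of the CH2 on ring A is fixed by the starting aldehyde and not by an electrophilic substitution. Aldehyde 3 comes from 1 by O-allylation at the non-chelated 4-OH to give 2, then methylation of one of the two equivalent chelated hydroxyls.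

Aldehyde 13 is cut at the C2–C3 bond of the future chroman (its CH2–CHO bond is made by one-carbon homologation). It goes back through enol ether 12 to benzaldehyde 11, which uses a cheap salicylaldehyde as the ring B source.

The prenyl group of 11 is traced through phenol 10 to the 1,1-dimethylallyl ether 9 by an aromatic Claisen shift. The only free ortho position of the ether oxygen is C3, between the two oxygens, which is where the prenyl group must go. Ether 9 comes from alkyne 8 by semihydrogenation, and 8 from 6 and 7 by propargylic etherification.

## Alternatives that were turned down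

Alternative 1: The pyran ring is cut at C8a–O1, C4a–C4 and O1–C2 at once. The precursors are the 2-silylaryl triflate 5-(benzyloxy)-3-methoxy-2-(trimethylsilyl)phenyl trifluoromethanesulfonate A3 and the acrolein 2-[4-methoxy-2-(methoxymethoxy)phenyl]prop-2-enal A2. In the forward step CsF releases the aryne from A3 and the aldehyde C=O of A2 adds across it, oxygen to the carbon remote from the methoxy group. The benzoxete opens to an o-quinone methide, and an oxa-6π electrocyclisation gives the isoflav-3-ene 7-(benzyloxy)-5-methoxy-3-[4-methoxy-2-(methoxymethoxy)phenyl]-2H-chromene A1.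
- For it: three bonds and the whole pyran ring form in one step from two simple partners. On convergence and bond count per step it is stronger than the chosen route.
- Against it: A1 is achiral, so C3 must be set afterwards by asymmetric hydrogenation of the C3=C4 bond, for example with an [Ir(cod)(phosphine–oxazoline)]BArF catalyst. That hydrogenation, and the hydrogenolysis of the benzyl ether, cannot coexist with a prenyl olefin. The prenyl group must therefore be introduced last, by metalation between the two oxygens of ring B on the complete isoflavan. A3 is a 1,2,3,5-tetrasubstituted arene that needs several steps, and A2 is prone to polymerise.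
- Comparison: the chosen strategy gives up the three-bond step. In its place it sets C3 in the ring-forming step and carries the prenyl group from the start.

Alternative 2: Ring B is built last on an enantiopure chroman. The precursors are the diazo enone (E)-1-diazo-4-[(3R)-7-(tert-butyldimethylsilyloxy)-5-methoxychroman-3-yl]but-3-en-2-one A5 and the ynol ether 1-methoxy-5-methylhex-4-en-1-yne A6. Irradiation causes a Wolff rearrangement to a vinylketene, whose carbonyl carbon adds to the prenyl-bearing alkyne carbon of A6 in a [2+2] step. A 4π opening of the vinylcyclobutenone, a 6π closure and tautomerisation give the 7-O-silyl ether of the target, (3R)-7-(tert-butyldimethylsilyloxy)-3-[2-hydroxy-4-methoxy-3-prenylphenyl]-5-methoxychroman A4.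
- For it: the contiguous OH, prenyl, OMe pattern of ring B forms with full regiocontrol in one step and with the 2'-OH free. The chosen route needs three steps for the prenyl group and a protecting group on ring B, so on this point alternative 2 is stronger. A4 is one desilylation from the target.
- Against it: the benzannulation does not create C3. An enantiopure 3-substituted chroman must be made separately, and in A5 the C3–H is γ to the enone and can be lost by dienolisation under basic diazo-transfer conditions. A5 needs a long linear sequence, A6 is a sensitive 1-alkoxyalkyne, and the ketene can also add to the prenyl olefin.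
- Comparison: the chosen strategy offers a much shorter sequence from two cheap benzaldehydes, with the stereocentre made catalytically in the convergent step.

Alternative 3: The O1–C2 bond is cut back to the prochiral oxetane 3-methoxy-5-(methoxymethoxy)-2-({3-[4-methoxy-2-(methoxymethoxy)-3-prenylphenyl]oxetan-3-yl}methyl)phenol A8. A chiral phosphoric acid activates the oxetane, and the ring A phenol opens one of the two enantiotopic CH2–O bonds in a 6-exo-tet closure. The product is the C3-quaternary chroman 3-(hydroxymethyl)-5-methoxy-7-(methoxymethoxy)-3-[4-methoxy-2-(methoxymethoxy)-3-prenylphenyl]chroman A7, as a single enantiomer. Oxidation to the aldehyde and decarbonylation with RhCl(PPh3)3 would then reveal C3–H with retention.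
- For it: the stereocentre is quaternary when it forms and cannot epimerise. The ring also closes directly at the right oxidation level. On configurational safety it is stronger than the chosen route, whose α-aryl aldehyde centre is labile until reduced.
- Against it: A8 has a quaternary carbon flanked by two ortho-substituted aryl units and needs a long synthesis. One carbon is installed only to be removed, which costs an oxidation and a stoichiometric rhodium decarbonylation of a hindered aldehyde near a prenyl olefin. The acetal groups must still be removed with acid beside the prenyl group.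
- Comparison: the chosen strategy reaches the same C3–H directly, without a sacrificial carbon and in fewer steps. It manages the lability of its intermediate by reducing it in the same flask.

Key step: step 10

## Route

Step 1
Reactants: 1 phloroglucinaldehyde (2,4,6-trihydroxybenzaldehyde)
Product: 2 allyl ether 2,6-dihydroxy-4-(prop-2-en-1-yloxy)benzaldehyde
Conditions: allyl bromide (1.0 equiv), KHCO3, DMF, 40 °C
Reagents that add atoms: allyl bromide, C=CCBr
Why: Williamson etherification; the 4-OH, para to the formyl group, is the most acidic hydroxyl and the only one not hydrogen-bonded to the carbonyl oxygen, so hydrogencarbonate ionises it alone and one equivalent of halide alkylates it. A dipolar aprotic solvent favours O- over C-allylation.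

Step 2
Reactants: 2 allyl ether 2,6-dihydroxy-4-(prop-2-en-1-yloxy)benzaldehyde
Product: 3 salicylaldehyde 2-hydroxy-6-methoxy-4-(prop-2-en-1-yloxy)benzaldehyde
Conditions: MeI (1.1 equiv), K2CO3 (1.0 equiv), acetone, rt
Reagents that add atoms: iodomethane, CI
Why: Williamson methylation; the two hydroxyls are equivalent, and after the first methylation the remaining one is locked in the chelate with the formyl group and reacts much more slowly, so the reaction should stop at the mono-methyl ether.

Step 3
Reactants: 3 salicylaldehyde 2-hydroxy-6-methoxy-4-(prop-2-en-1-yloxy)benzaldehyde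
Product: 5 sulfone 3-methoxy-2-[(4-methylbenzenesulfonyl)methyl]-5-(prop-2-en-1-yloxy)phenol, via benzylic alcohol 4 (not isolated)
Conditions: NaBH4, THF/MeOH, 0 °C; then HCO2H/H2O, sodium 4-methylbenzenesulfinate (3 equiv), 0 °C → rt
Reagents that add atoms: sodium 4-methylbenzenesulfinate, [Na+].Cc1ccc(cc1)S(=O)[O-]
Why: Hydride reduction gives the o-hydroxybenzyl alcohol 4; after the acid has destroyed excess hydride, this electron-rich alcohol ionises and the sulfinate captures the benzylic carbon at sulfur (SN1-type substitution), the sulfone being the thermodynamic product. Telescoping avoids isolating the labile alcohol, and the allyl ether tolerates formic acid.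

Step 4
Reactants: 6 2-hydroxy-4-methoxybenzaldehyde; 7 3-chloro-3-methylbut-1-yne
Product: 8 propargyl ether 4-methoxy-2-[(2-methylbut-3-yn-2-yl)oxy]benzaldehyde
Conditions: DBU, CuCl2·2H2O (cat.), MeCN, 0 °C → rt
Reagents that add atoms: none
Why: Copper-catalysed propargylic substitution; the copper acetylide of 7 loses chloride to give an electrophilic allenylidene-type species, which the phenoxide captures at the tertiary carbon. The low temperature avoids the thermal propargyl Claisen cyclisation to a chromene.

Step 5
Reactants: 8 propargyl ether 4-methoxy-2-[(2-methylbut-3-yn-2-yl)oxy]benzaldehyde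
Product: 9 allyl ether 4-methoxy-2-[(2-methylbut-3-en-2-yl)oxy]benzaldehyde
Conditions: H2 (1 atm), Pd/CaCO3 poisoned with Pb(OAc)2 (Lindlar catalyst), quinoline, EtOAc, rt
Reagents that add atoms: none
Why: Semihydrogenation of the terminal alkyne stops at the alkene on the poisoned catalyst; the aryl aldehyde and the aryl ether are not reduced under these conditions.

Step 6
Reactants: 9 allyl ether 4-methoxy-2-[(2-methylbut-3-en-2-yl)oxy]benzaldehyde
Product: 10 phenol 2-hydroxy-4-methoxy-3-(3-methylbut-2-en-1-yl)benzaldehyde
Conditions: PhNEt2, 140 °C
Reagents that add atoms: none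
Why: Aromatic Claisen rearrangement ([3,3], chair transition state); C1 carries the formyl group, so the allyl unit moves to the only free ortho position, C3, and allylic inversion converts the 1,1-dimethylallyl ether into the linear prenyl group. Tautomerisation restores the phenol, and tertiary allyl ethers rearrange at moderate temperature.

Step 7
Reactants: 10 phenol 2-hydroxy-4-methoxy-3-(3-methylbut-2-en-1-yl)benzaldehyde
Product: 11 benzaldehyde 4-methoxy-3-(3-methylbut-2-en-1-yl)-2-(prop-2-en-1-yloxy)benzaldehyde
Conditions: allyl bromide, K2CO3, DMF, 50 °C
Reagents that add atoms: allyl bromide, C=CCBr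
Why: Williamson etherification of the chelated, flanked phenol in a dipolar aprotic solvent; the allyl ether masks the phenol that would otherwise trap the future acetaldehyde as a lactol. Both positions ortho to it are substituted, so it cannot undergo its own Claisen shift, and it withstands the acid of step 9.

Step 8
Reactants: 11 benzaldehyde 4-methoxy-3-(3-methylbut-2-en-1-yl)-2-(prop-2-en-1-yloxy)benzaldehyde
Product: 12 enol ether 1-methoxy-4-(2-methoxyethenyl)-2-(3-methylbut-2-en-1-yl)-3-(prop-2-en-1-yloxy)benzene (E/Z mixture)
Conditions: Ph3P(CH2OMe)Cl, KOtBu, THF, 0 °C → rt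
Reagents that add atoms: (methoxymethyl)triphenylphosphonium chloride, COC[P+](c1ccccc1)(c1ccccc1)c1ccccc1.[Cl-]
Why: Wittig olefination with the α-methoxy ylide adds the one carbon that becomes C2; both enol ether isomers hydrolyse to the same aldehyde, and the aldehyde has no α-hydrogen for the basic ylide to remove.

Step 9
Reactants: 12 enol ether 1-methoxy-4-(2-methoxyethenyl)-2-(3-methylbut-2-en-1-yl)-3-(prop-2-en-1-yloxy)benzene
Product: 13 arylacetaldehyde 2-[4-methoxy-3-(3-methylbut-2-en-1-yl)-2-(prop-2-en-1-yloxy)phenyl]acetaldehyde
Conditions: aq. HCl (2 M), THF, rt → 40 °C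
Reagents that add atoms: water, O
Why: Acid-catalysed enol ether hydrolysis (C-protonation, oxocarbenium ion, hemiacetal, loss of methanol); allyl and methyl aryl ethers are stable to dilute aqueous acid. No free phenol lies ortho to the side chain or to the prenyl group, so neither benzofuran formation nor chroman closure can occur; the aldehyde is used without storage.

Step 10
Reactants: 5 sulfone 3-methoxy-2-[(4-methylbenzenesulfonyl)methyl]-5-(prop-2-en-1-yloxy)phenol; 13 arylacetaldehyde 2-[4-methoxy-3-(3-methylbut-2-en-1-yl)-2-(prop-2-en-1-yloxy)phenyl]acetaldehyde
Product: 16 diol 3-methoxy-2-[(2R)-3-hydroxy-2-[4-methoxy-3-(3-methylbut-2-en-1-yl)-2-(prop-2-en-1-yloxy)phenyl]propyl]-5-(prop-2-en-1-yloxy)phenol, via o-quinone methide 14 (not isolated), via chroman-2-ol 15 (not isolated)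
Conditions: (R)-2-[diphenyl(trimethylsilyloxy)methyl]pyrrolidine (20 mol%), Na2CO3, CH2Cl2, 0 °C → rt; then MeOH, NaBH4, 0 °C
Reagents that add atoms: none
Why: Carbonate deprotonates the phenol of 5 and the phenoxide expels the sulfinate (1,4-elimination) to give o-quinone methide 14, whose exocyclic CH2 is the future C4 and which stays at low concentration because the base is insoluble. Aldehyde 13 condenses with the amine to the aryl-conjugated E-enamine, whose nucleophilic carbon (future C3) adds to the CH2 of 14 in a Michael addition that rearomatises ring A and forms C3–C4; a concerted oxa-[4+2] addition to the enamine C=C would give the same product after hydrolysis. Hydrolysis of the iminium ion frees the catalyst, and the ring A phenol adds to the aldehyde carbon in a 6-exo-trig hemiacetalisation that forms O1–C2 and closes the pyran ring as chroman-2-ol 15, an anomeric mixture at a carbon that ends as CH2. The closest known reaction type is the secondary-amine-catalysed Michael addition and hemiacetalisation of aldehydes with o-quinone methides released in situ from 2-(sulfonylmethyl)phenols. C3 is the only lasting new stereocentre and is set by the catalyst: in the s-trans E-enamine the diphenyl(silyloxy)methyl group of the (R)-pyrrolidine covers the Si face of the enamine carbon, so 14 adds on the Re face, which is (3R) here because the aryl group outranks the new CH2 substituent; this assignment rests on the steric model and is to be confirmed on 16. The step needs an enantioselectivity that survives the lability of an α-aryl aldehyde; the α-branched product re-forms an enamine only slowly and is held almost wholly as the cyclic hemiacetal, the base is weak, and NaBH4 added to the same flask reduces the open form to diol 16 as soon as it appears. The allyl ethers, the prenyl group and the methyl ethers are inert to amine, carbonate and borohydride.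

Step 11
Reactants: 16 diol 3-methoxy-2-[(2R)-3-hydroxy-2-[4-methoxy-3-(3-methylbut-2-en-1-yl)-2-(prop-2-en-1-yloxy)phenyl]propyl]-5-(prop-2-en-1-yloxy)phenol
Product: 17 chroman (3R)-5-methoxy-3-[4-methoxy-3-(3-methylbut-2-en-1-yl)-2-(prop-2-en-1-yloxy)phenyl]-7-(prop-2-en-1-yloxy)-3,4-dihydro-2H-chromene
Conditions: PPh3, DIAD, THF, 0 °C → rt
Reagents that add atoms: none
Why: Intramolecular Mitsunobu etherification; the primary alcohol is activated as its alkoxyphosphonium ion and displaced by the ring A phenoxide in a 6-exo-tet SN2 closure that forms O1–C2. The reacting carbon is not stereogenic and C3 is not touched, so its configuration is kept.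

Step 12
Reactants: 17 chroman (3R)-5-methoxy-3-[4-methoxy-3-(3-methylbut-2-en-1-yl)-2-(prop-2-en-1-yloxy)phenyl]-7-(prop-2-en-1-yloxy)-3,4-dihydro-2H-chromene
Product: 18 target (3R)-3-[2-hydroxy-4-methoxy-3-(3-methylbut-2-en-1-yl)phenyl]-5-methoxy-3,4-dihydro-2H-chromen-7-ol
Conditions: Pd(PPh3)4 (5 mol%), morpholine, THF, rt
Reagents that add atoms: none
Why: Zerovalent palladium ionises both aryl allyl ethers to π-allyl complexes and phenoxides, and morpholine captures the allyl fragments (Tsuji–Trost-type deallylation). The conditions are neutral, so the prenyl olefin beside the freed 2'-OH is neither isomerised nor cyclised, and the methyl ethers and C3 are unaffected.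

## Compound list

1 | 2,4,6-trihydroxybenzaldehyde | O=Cc1c(O)cc(O)cc1O | starting material
2 | 2,6-dihydroxy-4-(prop-2-en-1-yloxy)benzaldehyde | C=CCOc1cc(O)c(C=O)c(O)c1 | intermediate
3 | 2-hydroxy-6-methoxy-4-(prop-2-en-1-yloxy)benzaldehyde | C=CCOc1cc(O)c(C=O)c(OC)c1 | intermediate
4 | 2-(hydroxymethyl)-3-methoxy-5-(prop-2-en-1-yloxy)phenol | C=CCOc1cc(O)c(CO)c(OC)c1 | intermediate (not isolated)
5 | 3-methoxy-2-[(4-methylbenzenesulfonyl)methyl]-5-(prop-2-en-1-yloxy)phenol | C=CCOc1cc(O)c(CS(=O)(=O)c2ccc(C)cc2)c(OC)c1 | intermediate
6 | 2-hydroxy-4-methoxybenzaldehyde | COc1ccc(C=O)c(O)c1 | starting material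
7 | 3-chloro-3-methylbut-1-yne | CC(C)(Cl)C#C | starting material
8 | 4-methoxy-2-[(2-methylbut-3-yn-2-yl)oxy]benzaldehyde | COc1ccc(C=O)c(OC(C)(C)C#C)c1 | intermediate
9 | 4-methoxy-2-[(2-methylbut-3-en-2-yl)oxy]benzaldehyde | COc1ccc(C=O)c(OC(C)(C)C=C)c1 | intermediate
10 | 2-hydroxy-4-methoxy-3-(3-methylbut-2-en-1-yl)benzaldehyde | COc1ccc(C=O)c(O)c1CC=C(C)C | intermediate
11 | 4-methoxy-3-(3-methylbut-2-en-1-yl)-2-(prop-2-en-1-yloxy)benzaldehyde | COc1ccc(C=O)c(OCC=C)c1CC=C(C)C | intermediate
12 | 1-methoxy-4-(2-methoxyethenyl)-2-(3-methylbut-2-en-1-yl)-3-(prop-2-en-1-yloxy)benzene (E/Z mixture) | COC=Cc1ccc(OC)c(CC=C(C)C)c1OCC=C | intermediate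
13 | 2-[4-methoxy-3-(3-methylbut-2-en-1-yl)-2-(prop-2-en-1-yloxy)phenyl]acetaldehyde | O=CCc1ccc(OC)c(CC=C(C)C)c1OCC=C | intermediate
14 | 5-methoxy-6-methylidene-3-(prop-2-en-1-yloxy)cyclohexa-2,4-dien-1-one | O=C1C=C(OCC=C)C=C(OC)C1=C | intermediate (not isolated)
15 | (3R)-5-methoxy-3-[4-methoxy-3-(3-methylbut-2-en-1-yl)-2-(prop-2-en-1-yloxy)phenyl]-7-(prop-2-en-1-yloxy)-3,4-dihydro-2H-chromen-2-ol (mixture of C2 anomers) | COc1cc(OCC=C)cc2c1C[C@H](c1ccc(OC)c(CC=C(C)C)c1OCC=C)C(O)O2 | intermediate (not isolated)
16 | 3-methoxy-2-[(2R)-3-hydroxy-2-[4-methoxy-3-(3-methylbut-2-en-1-yl)-2-(prop-2-en-1-yloxy)phenyl]propyl]-5-(prop-2-en-1-yloxy)phenol | COc1cc(OCC=C)cc(O)c1C[C@H](c1ccc(OC)c(CC=C(C)C)c1OCC=C)CO | intermediate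
17 | (3R)-5-methoxy-3-[4-methoxy-3-(3-methylbut-2-en-1-yl)-2-(prop-2-en-1-yloxy)phenyl]-7-(prop-2-en-1-yloxy)-3,4-dihydro-2H-chromene | COc1cc(OCC=C)cc2c1C[C@H](c1ccc(OC)c(CC=C(C)C)c1OCC=C)CO2 | intermediate
18 | (3R)-3-[2-hydroxy-4-methoxy-3-(3-methylbut-2-en-1-yl)phenyl]-5-methoxy-3,4-dihydro-2H-chromen-7-ol | COc1cc(O)cc2c1C[C@H](c1ccc(OC)c(CC=C(C)C)c1O)CO2 | target

## Step count and least certain steps

Total step count: 12. Longest linear sequence: 9 steps (steps 4 to 12, from 6 to 18); the ring A branch adds 3 steps (1 to 3) before the convergent step 10.

Step 10 (key step). The main danger is erosion of enantiopurity. A base-mediated, catalyst-free addition of the enol of 13 to the quinone methide gives racemic material, and the open hydroxy-aldehyde form of the lactol can epimerise before hydride reaches it. Self-condensation of the quinone methide and reversible N-alkylation of the catalyst would lower conversion. The fallback moves the stereo-determining event from C–C bond formation to the reduction. It sets out from 5 and 13, which are joined with achiral pyrrolidine (20 mol%) and Na2CO3 in CH2Cl2 to give the racemic chroman-2-ol F1. F1 is then hydrogenated under dynamic kinetic resolution with one enantiomer of RuCl2(xylBINAP)(DAIPEN), KOtBu and H2 in iPrOH. The base interconverts the enantiomers of the open α-aryl aldehyde while the chiral ruthenium hydride reduces one of them faster, and this catalyst type does not reduce isolated olefins. The sequence comes back to the route at 16.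

Step 3. The electron-rich o-hydroxybenzyl alcohol ionises very easily. If hydride is still present it can be reduced past the alcohol stage, and the ionised form can attack a second ring A, giving self-condensation. The fallback avoids the free alcohol. It sets out from 3, which undergoes reductive amination with dimethylamine and NaBH(OAc)3 to give the stable Mannich base 2-[(dimethylamino)methyl]-3-methoxy-5-(prop-2-en-1-yloxy)phenol F2. Heating F2 with sodium 4-methylbenzenesulfinate in aqueous HCO2H exchanges the amine for the sulfinate and comes back to the route at 5.

Step 9. Hydrolysis of a styryl enol ether can be slow, and forcing the acid invites aldol self-condensation of the arylacetaldehyde or hydration of the prenyl olefin. The fallback replaces hydrolysis by an isomerisation and skips 12. It sets out from 11, which is converted by Corey–Chaykovsky epoxidation (Me3SI, KOtBu, DMSO/THF) into the oxirane 2-[4-methoxy-3-(3-methylbut-2-en-1-yl)-2-(prop-2-en-1-yloxy)phenyl]oxirane F3. A Meinwald rearrangement with catalytic ZnBr2 in CH2Cl2 opens F3 to the benzylic cation, stabilised by the para methoxy group, and a hydride shift gives the aldehyde. The sequence comes back to the route at 13.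

Step 4. O-alkylation of the chelated, weakly nucleophilic phenoxide by a tertiary chloride can be slow, and then elimination of HCl from 7 competes and conversion stays incomplete. The fallback uses π-allyl chemistry and skips 8 and step 5. It sets out from 6, which reacts with tert-butyl 2-methylbut-3-en-2-yl carbonate F4 (from 2-methylbut-3-en-2-ol and Boc2O) and Pd(PPh3)4 in THF at 0 °C in a Tsuji–Trost etherification. The phenoxide attacks the more substituted terminus of the dimethylallyl complex, and the sequence comes back to the route at 9.

Step 1. Alkylation may run on to a second hydroxyl, or the phloroglucinol nucleus may be C-allylated. The fallback avoids a free phenoxide. It sets out from 1, which undergoes Mitsunobu etherification with allyl alcohol, PPh3 and DIAD in THF. The reaction selects the most acidic, non-chelated 4-OH and is strictly O-selective. It makes no new compound (F0) and comes back to the route at 2.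

## Further compounds

F1 | step 10 | racemic 5-methoxy-3-[4-methoxy-3-(3-methylbut-2-en-1-yl)-2-(prop-2-en-1-yloxy)phenyl]-7-(prop-2-en-1-yloxy)-3,4-dihydro-2H-chromen-2-ol | COc1cc(OCC=C)cc2c1CC(c1ccc(OC)c(CC=C(C)C)c1OCC=C)C(O)O2
F2 | step 3 | 2-[(dimethylamino)methyl]-3-methoxy-5-(prop-2-en-1-yloxy)phenol | CN(C)Cc1c(O)cc(OCC=C)cc1OC
F3 | step 9 | 2-[4-methoxy-3-(3-methylbut-2-en-1-yl)-2-(prop-2-en-1-yloxy)phenyl]oxirane | COc1ccc(C2CO2)c(OCC=C)c1CC=C(C)C
F4 | step 4 | tert-butyl 2-methylbut-3-en-2-yl carbonate | CC(C)(C)OC(=O)OC(C)(C)C=C
F0 | step 1 | none | none
A1 | alternative 1 | 7-(benzyloxy)-5-methoxy-3-[4-methoxy-2-(methoxymethoxy)phenyl]-2H-chromene | COc1cc(OCc3ccccc3)cc2c1C=C(c1ccc(OC)cc1OCOC)CO2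
A2 | alternative 1 | 2-[4-methoxy-2-(methoxymethoxy)phenyl]prop-2-enal | C=C(C=O)c1ccc(OC)cc1OCOC
A3 | alternative 1 | 5-(benzyloxy)-3-methoxy-2-(trimethylsilyl)phenyl trifluoromethanesulfonate | COc1cc(OCc2ccccc2)cc(OS(=O)(=O)C(F)(F)F)c1[Si](C)(C)C
A4 | alternative 2 | (3R)-7-(tert-butyldimethylsilyloxy)-3-[2-hydroxy-4-methoxy-3-(3-methylbut-2-en-1-yl)phenyl]-5-methoxy-3,4-dihydro-2H-chromene | COc1cc(O[Si](C)(C)C(C)(C)C)cc2c1C[C@H](c1ccc(OC)c(CC=C(C)C)c1O)CO2
A5 | alternative 2 | (E)-1-diazo-4-[(3R)-7-(tert-butyldimethylsilyloxy)-5-methoxy-3,4-dihydro-2H-chromen-3-yl]but-3-en-2-one | COc1cc(O[Si](C)(C)C(C)(C)C)cc2c1C[C@H](/C=C/C(=O)C=[N+]=[N-])CO2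
A6 | alternative 2 | 1-methoxy-5-methylhex-4-en-1-yne | COC#CCC=C(C)C
A7 | alternative 3 | 3-(hydroxymethyl)-5-methoxy-7-(methoxymethoxy)-3-[4-methoxy-2-(methoxymethoxy)-3-(3-methylbut-2-en-1-yl)phenyl]-3,4-dihydro-2H-chromene, single enantiomer | COc1cc(OCOC)cc2c1C[C@](CO)(c1ccc(OC)c(CC=C(C)C)c1OCOC)CO2
A8 | alternative 3 | 3-methoxy-5-(methoxymethoxy)-2-({3-[4-methoxy-2-(methoxymethoxy)-3-(3-methylbut-2-en-1-yl)phenyl]oxetan-3-yl}methyl)phenol | COc1cc(OCOC)cc(O)c1CC1(c2ccc(OC)c(CC=C(C)C)c2OCOC)COC1
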